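**Strategy.** The route rests on cutting the C7a'–C3a' bond of the primed butenolide (phthalide numbering, primes on the hydroxylated half). This bond is the middle of the 1,4-dicarbonyl array C1'–C7a'–C3a'–C3' and the third bridge of the bicyclo[2.2.2]octane built on the central cyclohexane C7'/C6'/C5'/C4'/C7/C6. The key step joins the α-carbons of two acetate arms, cis-1,4 on that ring, by oxidative coupling of their ester enolates, closing the bicycle in one operation. Its precursor is a cis-decalin: ring A ketalised at C7a, C6' silyloxy, a tert-butyl acetate arm at C7' and a methyl acetate arm at C4', all five stereocentres already in place.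

Key step: step 9

Locants: each half is numbered as a phthalide (C1 lactone carbonyl, O2, C3 butylidene-bearing carbon, C3a, C4–C7, C7a); the halves are joined by C6–C7' and C7–C4'; ring A is C3a–C4–C5–C6–C7–C7a.

Assumption: the facial sense of the oxazaborolidinium catalyst in step 2 is taken from the α-C–H···O binding model of acrylate-type dienophiles, which points to the (S)-prolinol-derived catalyst; should the antipode form, the (R)-catalyst is used and nothing else changes.

**Step 1**
Reactants: 1 methyl vinyl ketone
Product: 2 2-(triisopropylsilyloxy)buta-1,3-diene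
Conditions: TIPSOTf, Et3N, Et2O, 0 °C to rt
Reagents that add atoms: triisopropylsilyl trifluoromethanesulfonate, CC(C)[Si](OS(=O)(=O)C(F)(F)F)(C(C)C)C(C)C
Why: Soft enolisation of the methyl ketone and O-silylation traps the cross-conjugated enol as its silyl ether, the standard preparation of 2-siloxydienes; no stereocentre is formed.

**Step 2**
Reactants: 2 2-(triisopropylsilyloxy)buta-1,3-diene; 3 cyclohex-2-en-1-one
Product: 4 (4aR,8aS)-6-(triisopropylsilyloxy)-3,4,4a,5,8,8a-hexahydronaphthalen-1(2H)-one (cis-fused)
Conditions: (S)-3,3-diphenyl-1-(o-tolyl)tetrahydro-1H,3H-pyrrolo[1,2-c][1,3,2]oxazaborole (20 mol %), Tf2NH (18 mol %), CH2Cl2, −78 to −20 °C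
Reagents that add atoms: 2-(triisopropylsilyloxy)buta-1,3-diene (2), C=CC(=C)O[Si](C(C)C)(C(C)C)C(C)C
Why: Catalytic enantioselective Diels–Alder reaction under a chiral oxazaborolidinium Lewis acid: the 2-siloxy group steers the nucleophilic diene terminus to the enone β-carbon (C6), suprafacial addition makes the C6/C7 fusion cis, and the catalyst-bound enone is attacked on its open face, which sets the absolute configuration of both centres.

**Step 3**
Reactants: 4 cis-fused adduct
Product: 5 (4aR,8aS)-1,1-(ethylenedioxy)-6-(triisopropylsilyloxy)-1,2,3,4,4a,5,8,8a-octahydronaphthalene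
Conditions: (TMSOCH2)2, TMSOTf (2 mol %), CH2Cl2, −78 °C; pyridine quench
Reagents that add atoms: 1,2-bis(trimethylsilyloxy)ethane, C[Si](C)(C)OCCO[Si](C)(C)C
Why: Noyori ketalisation under aprotic conditions at low temperature should convert the only ketone (C7a) into the dioxolane without epimerising the adjacent C7 or cleaving the hindered enol silyl ether; no new stereocentre.

**Step 4**
Reactants: 5 ketal enol silyl ether
Product: 6 (4aR,8aR)-5,5-(ethylenedioxy)-4a,5,6,7,8,8a-hexahydronaphthalen-2(1H)-one (cis-fused enone, C6' ketone, C5'=C4')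
Conditions: Pd(OAc)2 (1.1 equiv), MeCN, rt to 40 °C
Reagents that add atoms: none
Why: Saegusa–Ito oxidation: the palladium enolate formed at C5' can lose a β-hydrogen only from C4', which places the enone double bond at C5'=C4' next to C7 and leaves the fusion centres untouched.

**Step 5**
Reactants: 6 cis-fused enone; 7 tert-butyl bromoacetate
Product: 9 enone carrying a CH2CO2t-Bu arm at C7' anti to ring A, via lithium dienolate 8 (not isolated)
Conditions: LDA, THF, −78 °C; then 7, DMPU, −78 to −40 °C
Reagents that add atoms: tert-butyl bromoacetate (7), BrCC(=O)OC(C)(C)C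
Why: Kinetic α'-deprotonation gives the cross-conjugated dienolate, and its SN2 alkylation at C7' should occur anti to the adjacent C6–C5 bond (convex face of the cis-fused bicycle), which sets C7' with the arm trans to ring A.

**Step 6**
Reactants: 9 C7'-alkylated enone; 10 1-(tert-butyldimethylsilyloxy)-1-methoxyethene
Product: 12 C6' ketone with CH2CO2t-Bu at C7' and CH2CO2Me at C4' (arms cis to each other and anti to ring A), via silyl enol ether 11 (not isolated)
Conditions: 10, LiClO4 (3 M in Et2O), rt; then n-Bu4NF, AcOH, THF, 0 °C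
Reagents that add atoms: 1-(tert-butyldimethylsilyloxy)-1-methoxyethene (10), C=C(OC)O[Si](C)(C)C(C)(C)C
Why: Mukaiyama–Michael addition under mild LiClO4 activation (tolerated by ketal and tert-butyl ester): the ketene acetal should attack C4' anti to the neighbouring C7–C7a bond that carries the spiro-ketal, setting C4', and buffered fluoride then releases the ketone from the regiodefined enol silyl ether without disturbing C7'.

**Step 7**
Reactants: 12 keto diester
Product: 13 C6' alcohol with the hydroxyl cis to both acetate arms
Conditions: LiBH(s-Bu)3 (L-Selectride), THF, −78 °C; AcOH quench at −78 °C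
Reagents that add atoms: none
Why: Diastereoselective ketone reduction with a bulky trialkylborohydride: hydride should arrive on the face opposite the two arms (equatorial attack, the usual cis-selective outcome for 2-substituted cyclohexanones), setting C6', while the tert-butyl ester on the vicinal arm and the cold acidic quench keep the cis-γ-alkoxide from lactonising.

**Step 8**
Reactants: 13 alcohol
Product: 14 C6' triisopropylsilyl ether (coupling precursor: cis-decalin, C7a dioxolane, C7' CH2CO2t-Bu, C4' CH2CO2Me)
Conditions: TIPSOTf, 2,6-lutidine, CH2Cl2, −40 to 0 °C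
Reagents that add atoms: triisopropylsilyl trifluoromethanesulfonate, CC(C)[Si](OS(=O)(=O)C(F)(F)F)(C(C)C)C(C)C
Why: Silyl triflate silylation protects the hindered secondary alcohol as an ether chosen to survive amide base, Grignard reagent and the aqueous acid of step 12; no stereocentre is affected.

**Step 9**
Reactants: 14 coupling precursor
Product: 16 bicyclo[2.2.2]octane succinate (tert-butyl ester on C7a', methyl ester on C3a', trans; C7a dioxolane, C6' OTIPS), via dilithium bis-enolate 15 (not isolated)
Conditions: LDA (2.3 equiv), THF, −78 °C; cannulated slowly into Fe(acac)3 (2.4 equiv), THF, −78 °C to rt, final 0.005 M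
Reagents that add atoms: none
Why: Double deprotonation gives the dilithium bis(ester enolate) 15; trivalent iron oxidises one enolate to an α-ester radical, which adds to the enolate carbon of the other arm, and a second one-electron oxidation of the resulting radical anion gives the succinate. The closest known reaction type is the intramolecular oxidative coupling of dienolates with Fe(acac)3, CuCl2 or iodine, which has closed carbocycles from diesters and bicyclo[2.2.2] cores from tethered enolates. The new ring C7a'–C7'–C6'–C5'–C4'–C3a' closes in the 6-exo-trig mode across the boat form of the central ring, so that C7' and C4' become bridgeheads. The face of the new bridge is dictated by C7' and C4' (both arms anti to ring A), and the new centres C7a' and C3a' are expected trans, the C7a' ester turning away from the C6' silyloxy group; both centres are removed in step 10, so any diastereomer mixture converges. The step needs ring closure to outrun dimerisation and Claisen condensation, which the cis-1,4 placement of the arms, inverse addition at high dilution, low temperature and the hindered tert-butyl ester should secure. No cross-selectivity between the two unlike enolates is needed, because only their mutual coupling gives a six-membered ring.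

**Step 10**
Reactants: 16 succinate
Product: 20 bicyclo[2.2.2]oct-2-ene diester (C7a'=C3a', CO2t-Bu on C7a', CO2Me on C3a'), via lithium ester enolate 17 (not isolated), via selenide 18 (not isolated), via selenoxide 19 (not isolated)
Conditions: LDA (1.3 equiv), THF, −78 to −40 °C; PhSeBr, −78 °C; then 30% H2O2, pyridine, CH2Cl2, 0 °C to rt
Reagents that add atoms: none
Why: α-Selenenylation of an ester enolate followed by selenoxide syn-elimination: selenium should enter anti to the neighbouring ester and hence syn to the adjacent hydrogen on the eclipsed bridge, the only non-bridgehead β-hydrogen, so elimination can only give the C7a'=C3a' double bond (deprotonation at either ester leads to the same alkene).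

**Step 11**
Reactants: 20 ene diester; 21 n-butylmagnesium chloride
Product: 23 C3' butyl ketone (pentanoyl on C3a', CO2t-Bu on C7a'), via Weinreb amide 22 (not isolated)
Conditions: MeNH(OMe)·HCl, i-PrMgCl, THF, −20 to 0 °C; then 21, −20 to 0 °C; aq. NH4Cl
Reagents that add atoms: n-butylmagnesium chloride (21), CCCC[Mg]Cl
Why: Weinreb ketone synthesis run in one flask: the magnesium amide of N,O-dimethylhydroxylamine should attack only the methyl ester (the tert-butyl ester is inert), and the N-methoxy-N-methylamide takes up one butyl group as a chelated adduct that releases the ketone on work-up, the tetrasubstituted alkene being closed to conjugate addition.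

**Step 12**
Reactants: 23 keto tert-butyl ester
Product: 25 (Z)-3'-butylidene butenolide with ring A C7a ketone and C6' OTIPS, via hydroxybutenolide 24 (not isolated)
Conditions: TFA/CH2Cl2/H2O (10:10:1), 0 °C to rt; evaporate; then p-TsOH·H2O (cat.), PhMe, 80 °C
Reagents that add atoms: water, O
Why: Acidolysis of the tert-butyl ester gives a cis-γ-keto acid that closes to the 3'-hydroxybutenolide while the dioxolane is hydrolysed, and acid-catalysed dehydration through the acyloxy-stabilised cation should give the thermodynamically preferred (Z)-enol lactone (enol lactonisation, the classical route to alkylidene phthalides).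

**Step 13**
Reactants: 25 ring A ketone; 26 pentanoyl chloride
Product: 27 C3a-pentanoyl 1,3-diketone (drawn as the C7a enol)
Conditions: 26, MgBr2·OEt2, i-Pr2NEt, CH2Cl2, rt
Reagents that add atoms: pentanoyl chloride (26), CCCCC(=O)Cl
Why: Soft enolisation and C-acylation (Claisen-type acylation of a magnesium enolate) should occur at the only accessible α-carbon C3a, since C7 is a hindered ring-fusion methine, and is driven by the chelated magnesium diketonate; the enolised product has no new stereocentre.

**Step 14**
Reactants: 27 1,3-diketone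
Product: 28 C7a enol triflate (C7a=C3a, pentanoyl on C3a)
Conditions: Tf2O, i-Pr2NEt, CH2Cl2, −78 °C
Reagents that add atoms: trifluoromethanesulfonic anhydride, O=S(=O)(OS(=O)(=O)C(F)(F)F)C(F)(F)F
Why: O-Sulfonylation of the diketone enolate: 2-acylcyclohexanones are enolised and trapped preferentially with the double bond inside the six-membered ring, which should put the triflate on C7a, leave the pentanoyl ketone free and fix the cis relation of both groups needed in step 15.

**Step 15**
Reactants: 28 enol triflate; 29 carbon monoxide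
Product: 30 C6' O-triisopropylsilyl ether of the target
Conditions: PdCl2(PPh3)2 (5 mol %), Et3N, CO (10 atm), MeCN, 60 °C
Reagents that add atoms: carbon monoxide (29), [C-]#[O+]
Why: Palladium-catalysed carbonylative lactonisation: oxidative addition into the C7a–OTf bond, CO insertion and capture of the acyl–palladium bond by the enol oxygen of the cis pentanoyl ketone (the reaction type used for alkylidene butenolides and phthalides from β-halo enones and o-haloaryl ketones) should close the second lactone, the (Z)-butylidene geometry being the outcome of the (Z)-enolate and the thermodynamic one.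

**Step 16**
Reactants: 30 silyl ether
Product: 31 target CNP0289078.1
Conditions: HF·pyridine, THF/pyridine, 0 °C to rt
Reagents that add atoms: none
Why: Fluoride cleavage of the silyl ether under acidic, non-basic conditions should leave both enol lactones intact and release the C6' hydroxyl with its configuration unchanged.

**Compound list**
1 | methyl vinyl ketone (but-3-en-2-one) | CC(=O)C=C | starting material
2 | 2-(triisopropylsilyloxy)buta-1,3-diene | C=CC(=C)O[Si](C(C)C)(C(C)C)C(C)C | intermediate
3 | cyclohex-2-en-1-one | O=C1C=CCCC1 | starting material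
4 | (4aR,8aS)-6-(triisopropylsilyloxy)-3,4,4a,5,8,8a-hexahydronaphthalen-1(2H)-one, cis-fused | O=C1CCC[C@@H]2CC(O[Si](C(C)C)(C(C)C)C(C)C)=CC[C@H]12 | intermediate
5 | (4aR,8aS)-1,1-(ethylenedioxy)-6-(triisopropylsilyloxy)-1,2,3,4,4a,5,8,8a-octahydronaphthalene | C12(OCCO1)CCC[C@@H]3CC(O[Si](C(C)C)(C(C)C)C(C)C)=CC[C@H]23 | intermediate
6 | (4aR,8aR)-5,5-(ethylenedioxy)-4a,5,6,7,8,8a-hexahydronaphthalen-2(1H)-one, cis-fused enone | C12(OCCO1)CCC[C@@H]3CC(=O)C=C[C@H]23 | intermediate
7 | tert-butyl bromoacetate | BrCC(=O)OC(C)(C)C | starting material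
8 | lithium cross-conjugated dienolate of 6 (C7'=C6'(OLi)–C5'=C4') | C12(OCCO1)CCC[C@@H]3C=C(O[Li])C=C[C@H]23 | intermediate
9 | enone 6 with a CH2CO2t-Bu arm at C7', trans to the C6–C5 bond | C12(OCCO1)CCC[C@@H]3[C@@H](CC(=O)OC(C)(C)C)C(=O)C=C[C@H]23 | intermediate
10 | 1-(tert-butyldimethylsilyloxy)-1-methoxyethene | C=C(OC)O[Si](C)(C)C(C)(C)C | starting material
11 | C6' tert-butyldimethylsilyl enol ether (C6'=C5') with C7' tert-butyl and C4' methyl acetate arms | C12(OCCO1)CCC[C@@H]3[C@@H](CC(=O)OC(C)(C)C)C(O[Si](C)(C)C(C)(C)C)=C[C@@H](CC(=O)OC)[C@H]23 | intermediate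
12 | C6' ketone with CH2CO2t-Bu at C7' and CH2CO2Me at C4', arms cis to each other and anti to ring A | C12(OCCO1)CCC[C@@H]3[C@@H](CC(=O)OC(C)(C)C)C(=O)C[C@@H](CC(=O)OC)[C@H]23 | intermediate
13 | C6' alcohol, hydroxyl cis to both arms | C12(OCCO1)CCC[C@@H]3[C@@H](CC(=O)OC(C)(C)C)[C@@H](O)C[C@@H](CC(=O)OC)[C@H]23 | intermediate
14 | C6' triisopropylsilyl ether of 13 (coupling precursor) | C12(OCCO1)CCC[C@@H]3[C@@H](CC(=O)OC(C)(C)C)[C@@H](O[Si](C(C)C)(C(C)C)C(C)C)C[C@@H](CC(=O)OC)[C@H]23 | intermediate
15 | dilithium bis(ester enolate) of 14 | C12(OCCO1)CCC[C@@H]3[C@@H](C=C(O[Li])OC(C)(C)C)[C@@H](O[Si](C(C)C)(C(C)C)C(C)C)C[C@@H](C=C(O[Li])OC)[C@H]23 | intermediate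
16 | bicyclo[2.2.2]octane succinate: CO2t-Bu on C7a', CO2Me on C3a', trans | C12(OCCO1)CCC[C@@H]3[C@H]4[C@@H](C(=O)OC(C)(C)C)[C@H](C(=O)OC)[C@H](C[C@@H]4O[Si](C(C)C)(C(C)C)C(C)C)[C@H]23 | intermediate
17 | lithium enolate of the C3a' methyl ester of 16 | C12(OCCO1)CCC[C@@H]3[C@H]4[C@@H](C(=O)OC(C)(C)C)C(=C(O[Li])OC)[C@H](C[C@@H]4O[Si](C(C)C)(C(C)C)C(C)C)[C@H]23 | intermediate
18 | C3a' phenylselenide of 16, selenium syn to H-7a' | C12(OCCO1)CCC[C@@H]3[C@H]4[C@@H](C(=O)OC(C)(C)C)[C@](C(=O)OC)([Se]c5ccccc5)[C@H](C[C@@H]4O[Si](C(C)C)(C(C)C)C(C)C)[C@H]23 | intermediate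
19 | selenoxide of 18 | C12(OCCO1)CCC[C@@H]3[C@H]4[C@@H](C(=O)OC(C)(C)C)[C@](C(=O)OC)([Se](=O)c5ccccc5)[C@H](C[C@@H]4O[Si](C(C)C)(C(C)C)C(C)C)[C@H]23 | intermediate
20 | bicyclo[2.2.2]oct-2-ene diester: C7a'=C3a', CO2t-Bu on C7a', CO2Me on C3a' | C12(OCCO1)CCC[C@@H]3[C@H]4C(C(=O)OC(C)(C)C)=C(C(=O)OC)[C@H](C[C@@H]4O[Si](C(C)C)(C(C)C)C(C)C)[C@H]23 | intermediate
21 | n-butylmagnesium chloride | CCCC[Mg]Cl | starting material
22 | C3' N-methoxy-N-methylamide, tert-butyl ester retained | C12(OCCO1)CCC[C@@H]3[C@H]4C(C(=O)OC(C)(C)C)=C(C(=O)N(C)OC)[C@H](C[C@@H]4O[Si](C(C)C)(C(C)C)C(C)C)[C@H]23 | intermediate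
23 | C3' butyl ketone: pentanoyl on C3a', CO2t-Bu on C7a' | C12(OCCO1)CCC[C@@H]3[C@H]4C(C(=O)OC(C)(C)C)=C(C(=O)CCCC)[C@H](C[C@@H]4O[Si](C(C)C)(C(C)C)C(C)C)[C@H]23 | intermediate
24 | 3'-butyl-3'-hydroxybutenolide with C7a ketone (both C3' epimers) | O=C1CCC[C@@H]2[C@H]3C4=C(C(O)(CCCC)OC4=O)[C@H](C[C@@H]3O[Si](C(C)C)(C(C)C)C(C)C)[C@H]12 | intermediate
25 | (Z)-3'-butylidene butenolide with C7a ketone and C6' OTIPS | O=C1CCC[C@@H]2[C@H]3C4=C(/C(=C/CCC)OC4=O)[C@H](C[C@@H]3O[Si](C(C)C)(C(C)C)C(C)C)[C@H]12 | intermediate
26 | pentanoyl chloride | CCCCC(=O)Cl | starting material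
27 | C3a-pentanoyl derivative of 25, C7a enol form | OC2=C(C(=O)CCCC)CC[C@@H]1[C@H]3C4=C(/C(=C/CCC)OC4=O)[C@H](C[C@@H]3O[Si](C(C)C)(C(C)C)C(C)C)[C@H]21 | intermediate
28 | C7a enol triflate of 27 | FC(F)(F)S(=O)(=O)OC2=C(C(=O)CCCC)CC[C@@H]1[C@H]3C4=C(/C(=C/CCC)OC4=O)[C@H](C[C@@H]3O[Si](C(C)C)(C(C)C)C(C)C)[C@H]21 | intermediate
29 | carbon monoxide | [C-]#[O+] | starting material
30 | C6' O-triisopropylsilyl ether of the target | CCC/C=C1\OC(=O)C2=C1CC[C@@H]1[C@H]3C4=C(/C(=C/CCC)OC4=O)[C@H](C[C@@H]3O[Si](C(C)C)(C(C)C)C(C)C)[C@H]21 | intermediate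
31 | CNP0289078.1 | CCC/C=C1\OC(=O)C2=C1CC[C@@H]1[C@H]3C4=C(/C(=C/CCC)OC4=O)[C@H](C[C@@H]3O)[C@H]21 | target

**Step count and risks**

Total step count: 16. Longest linear sequence: 16 steps (1 to 31; all steps lie on one line, with 3, 7, 10, 21, 26 and 29 entering as reagents).

Steps most likely to fail:

1. Step 9. The ring closure may be too slow, so that the bis-enolate dimerises, undergoes Claisen condensation or is quenched by proton transfer before both one-electron oxidations have taken place. Fallback: setting out from 14, the bis-enolate is trapped with TMSCl as the neutral bis(trimethylsilyl ketene acetal) of 14 F1, which is freed from salts and amine by filtration through a non-acidic support. F1 is then oxidised with (NH4)2Ce(NO3)6 and NaHCO3 in MeCN at low temperature (oxidative coupling of silyl ketene acetals through the radical cation). This takes aggregated lithium enolates and free base out of the coupling event and returns to the route at 16.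

2. Step 2. The unactivated cyclic enone may react too slowly under the chiral catalyst, the diene may be lost to protodesilylation, or the facial bias may be insufficient or inverted. Fallback: setting out from 2 and 3, the cycloaddition is run with an achiral promoter (MeAlCl2, CH2Cl2, low temperature), which gives 4 together with the enantiomer of 4 F2. Steps 3 and 4 carry this racemate on to 5 with the enantiomer of 5 F3, and then to 6 with the enantiomer of 6 F4. Preparative chromatography on a chiral stationary phase separates 6 from F4, and the configuration of the collected antipode is secured on a crystalline derivative before step 5. The route is rejoined at 6.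

3. Step 14. Sulfonylation may occur on the side-chain oxygen of the 1,3-diketone, or give mixtures, because the ring oxygen is flanked by the hindered C7. Fallback: setting out from 25 (27 and 28 are bypassed), Vilsmeier–Haack–Arnold bromoformylation (PBr3, DMF, CHCl3) places bromine on the former carbonyl carbon C7a and the formyl group on C3a, with no choice between two carbonyls, giving the C7a-bromo C3a-formyl alkene F5. Aldehyde-selective addition of n-BuTi(OiPr)3 (from 21 and ClTi(OiPr)3), which spares the enol lactone, gives the allylic alcohol F6. Dess–Martin oxidation gives the β-bromo enone F7. Carbonylative lactonisation of F7 under the conditions of step 15 (known for β-bromo-α,β-unsaturated ketones) returns to the route at 30.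

Further compounds
F1 | step 9 | bis(trimethylsilyl ketene acetal) of 14 | C12(OCCO1)CCC[C@@H]3[C@@H](C=C(O[Si](C)(C)C)OC(C)(C)C)[C@@H](O[Si](C(C)C)(C(C)C)C(C)C)C[C@@H](C=C(O[Si](C)(C)C)OC)[C@H]23
F2 | step 2 | enantiomer of 4, (4aS,8aR) | O=C1CCC[C@H]2CC(O[Si](C(C)C)(C(C)C)C(C)C)=CC[C@@H]12
F3 | step 2 | enantiomer of 5, (4aS,8aR) | C12(OCCO1)CCC[C@H]3CC(O[Si](C(C)C)(C(C)C)C(C)C)=CC[C@@H]23
F4 | step 2 | enantiomer of 6, (4aS,8aS) | C12(OCCO1)CCC[C@H]3CC(=O)C=C[C@@H]23
F5 | step 14 | C7a-bromo C3a-formyl alkene derived from 25 | BrC2=C(C=O)CC[C@@H]1[C@H]3C4=C(/C(=C/CCC)OC4=O)[C@H](C[C@@H]3O[Si](C(C)C)(C(C)C)C(C)C)[C@H]21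
F6 | step 14 | C7a-bromo C3a-(1-hydroxypentyl) alkene, both carbinol epimers | BrC2=C(C(O)CCCC)CC[C@@H]1[C@H]3C4=C(/C(=C/CCC)OC4=O)[C@H](C[C@@H]3O[Si](C(C)C)(C(C)C)C(C)C)[C@H]21
F7 | step 14 | C7a-bromo C3a-pentanoyl alkene (β-bromo enone) | BrC2=C(C(=O)CCCC)CC[C@@H]1[C@H]3C4=C(/C(=C/CCC)OC4=O)[C@H](C[C@@H]3O[Si](C(C)C)(C(C)C)C(C)C)[C@H]21
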